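Abbreviations: TBS = tert-butyldimethylsilyl, Ms = methanesulfonyl, Bn = benzyl. Benzofuran numbering is used: O1, C2, C3, C3a, C4–C7, C7a. Ring A is the benzo ring, ring B the five-membered oxygen ring, ring C the aryl group on C2.

## Analysis of the target

The target 19 is a neolignan built on a 2,3-dihydrobenzofuran, with ring C (4-hydroxy-3-methoxyphenyl) on C2. Ring A carries a methoxy group at C7 and a 3-(sulfooxy)propyl chain at C5, and C3 carries a hydroxymethyl group. The two stereocentres are adjacent, C2 (S) and C3 (R), and the aryl and hydroxymethyl groups are trans on ring B. Three functions are sensitive. The alkyl hydrogen sulfate is acid-labile and very polar. The free phenol sits para to the benzylic C2–O1 bond and can open it in a quinone-methide manner under acid or hot base. The C2–O1 bond itself is a benzylic ether and can be hydrogenolysed. The synthesis is hard for two reasons: the trans stereodiad must be made in one absolute sense, and three hydroxyl groups must be told apart so that only the chain oxygen is sulfated. The plan rests on one feature: ring A is bonded to ring B through C7a–O1 and C3a–C3 on adjacent carbons, directly beside the C7 methoxy group. This is the pattern of a 2-iodoanisole with one free ortho position, and O1–C2–C3 is the three-atom unit of an epoxide.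

## Retrosynthetic reasoning

**Phenol last (19 from 17).** The final bond cut is the S–O bond of an aryl mesylate. The mesylate keeps the phenol from being sulfated, makes ring C electron-poor for the key step, and is removed by base, to which an alkyl sulfate monoanion is inert. Cold acidification of the resulting salt 18 then gives 19.

**Hydroxymethyl group (17 from 16).** The C3 hydroxymethyl group is carried as a benzyl ether and freed by hydrogenolysis after the sulfate is in place. A small ether was chosen because it stays put beside a transient alkoxide in the key step, where an ester could migrate.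

**Sulfate (16 from 14, 14 from 13).** The O–S bond is formed when the chain hydroxyl is the only free one. The chain oxygen therefore travels as a silyl ether, removable without touching the benzyl ether or the mesylate.

**Key disconnection (13 from 6 and 12).** Ring B is cut at C3–C3a and O1–C7a. This removes the whole heterocycle in one step and leaves two fragments of similar size: aryl iodide 6 and cis-epoxide 12. The forward reaction, with palladium and a strained bicyclic alkene as transient mediator, must attach C3 of the epoxide to the free ortho carbon of 6 with inversion. It must then close the C–O bond at the carbon that bore iodine. The C7 methoxy group of 6 blocks the second ortho position. Inversion at C3 with an untouched C2–O bond turns the cis-epoxide into the trans product, so both configurations of 13 are read from 12.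

**Epoxide (12 from 11).** The two C–O bonds of the epoxide come from enantioselective oxygen transfer to Z-alkene 11 by a chiral manganese–salen catalyst. Z-aryl alkenes are the best substrate class for this reaction.

**Z-alkene (11 from 10, 10 from 8 and 9, 8 from 7).** The Z geometry is taken from syn semihydrogenation of alkyne 10, which is made by alkynylation of aryl bromide 8 with alkyne 9. Bromide 8 is the mesylate of phenol 7. Olefination of an aldehyde with a 2-alkoxyethylidene phosphorane was set aside: such ylides can lose the β-alkoxide, and their Z-selectivity is not complete.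

**Aryl iodide (6 from 4, 4 from 1 and 2).** The C–I bond is made from a C–N bond through diazonium salt 5, so the iodine position is fixed by the amino group of 1. The chain is attached at the bromide of 1 by alkyl–aryl coupling of borane 3, obtained from alkene 2. Directed lithiation of a meta-alkylanisole was set aside because its two ortho positions are not reliably distinguished, and electrophilic iodination would go para to the methoxy group.

## Alternatives that were turned down

**Alternative 1:** [4+1] annulation of an ortho-quinone methide with a benzylic sulfur ylide.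
- Disconnection: C2–C3 and O1–C2. C2 arrives as the ylide carbon and ring A carries C3 as a masked methide carbon.
- Forward key step: a carbonate base would eliminate sulfinate from sulfone A2 and deprotonate sulfonium salt A3. The ylide adds to the methide carbon (C2–C3), and the phenoxide displaces the sulfide at C2 in a 5-exo-tet closure to give A1.
- For it: metal-free and mild; the closure is inherently trans-selective; the reaction type is established for aryl-substituted methides. A1 carries two benzyl ethers, so one hydrogenolysis would free both oxygens. On the endgame it is one step shorter than the chosen route.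
- Against it here: the methide carbon would bear a benzyloxymethyl group. Alkyl-type ortho-quinone methides are short-lived and can tautomerise (here to an enol ether) or lose the alkoxy group. Absolute configuration at both new centres would need a chiral sulfide in place of the thiolane of A3, with induction that cannot be predicted for this electron-rich ylide. A2 needs ortho-formylation of a ring A phenol, addition of an alkoxymethyl nucleophile and sulfinate exchange, about four extra steps.
- Comparison: the chosen strategy gives up the shorter endgame. In its place it takes absolute configuration by stereospecific transfer from an enantioenriched epoxide and avoids a labile intermediate.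

**Alternative 2:** oxidative ring contraction of a flavanone.
- Disconnection: only C3–C3a is formed, by a 1,2-shift of ring A.
- Forward key step: (S)-flavanone A5 would be treated with an aryl-λ3-iodane diacetate and acid in an orthoformate. The enol ether is iodinated at C3 of the flavanone, ring A carbon C4a migrates from C4 to C3, the six-membered ring contracts to ring B, and the old carbonyl carbon becomes the methyl ester of A4.
- For it: every step is of a known type. C2 can be set by asymmetric conjugate addition of an arylboronic acid to a chromone. The trans ester is the thermodynamic product. The deactivated ring C suppresses a competing shift of ring C. On precedent this alternative is the stronger one.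
- Against it: the ester must be reduced and protected, and the chain must be attached afterwards through the C5 bromide. The sequence is linear and about eight steps long before the chain-bearing dihydrobenzofuran is in hand. The C2 centre can be lost by reversible retro-oxa-Michael opening to a chalcone.
- Comparison: the chosen strategy is shorter, convergent, and delivers C3 at the right oxidation level. Because Alternative 2 rests on known chemistry, it is kept as the fallback for the key step.

**Alternative 3:** para-quinone methide cyclisation.
- Disconnection: O1–C2 alone; the C3 stereocentre is set beforehand in 2,3-diarylpropanol A7.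
- Forward key step: a silver oxidant would convert the ring C phenol of A7 into the para-quinone methide across C2. The ring A phenol adds to the methide carbon in a 5-exo-trig closure, trans to the C3 substituent, to give A6.
- For it: biomimetic; trans closure is substrate-controlled; the ring C phenol ends up free without a protecting group. On these points it is at least as strong as the chosen route.
- Against it: A7 has two free phenols and the oxidant must choose the right one. The quinone methide has an acidic C3–H and can tautomerise to a stilbene, erasing the only preset stereocentre. A7 needs an auxiliary-controlled alkylation or an asymmetric hydrogenation and six to eight steps. The bromide must still be exchanged for the chain. The free phenol of A6 must be masked again before sulfation, so the saving is lost.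
- Comparison: the chosen strategy makes ring B and both its bonds to ring A in one step from fragments of two and four steps. The phenol stays masked by the same group that tunes the key step.

Key step: step 7

Remark 1: the target is drawn as the free hydrogen sulfate; it is assumed that this form is obtained by cold acidification of the salt from the last step, the salt being the practical storage form.
Remark 2: palladium-bound species of catalytic cycles are described in words and carry no compound numbers.
Remark 3: compounds 1, 2, 7 and 9 are taken to be commercially available.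

## Route

Step 1
Reactants: 1 4-bromo-2-methoxyaniline; 2 tert-butyl(dimethyl)(prop-2-en-1-yloxy)silane
Product: 4 4-[3-(tert-butyldimethylsilyloxy)propyl]-2-methoxyaniline, via B-alkyl-9-BBN adduct 3 (not isolated)
Conditions: 2, 9-BBN, THF, 0 °C to rt; then 1, Pd(OAc)2, SPhos, K3PO4 (aq), THF, 60 °C
Reagents that add atoms: 9-borabicyclo[3.3.1]nonane (9-BBN), B1C2CCCC1CCC2 (its atoms are in intermediate 3 only; none remain in 4)
Why: 9-BBN adds anti-Markovnikov to the terminal alkene of 2, and the primary alkylborane 3 should undergo B-alkyl Suzuki–Miyaura coupling at the C–Br bond of 1; the free amine and the silyl ether tolerate the phosphate base.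

Step 2
Reactants: 4 4-[3-(tert-butyldimethylsilyloxy)propyl]-2-methoxyaniline
Product: 6 tert-butyl[3-(4-iodo-3-methoxyphenyl)propoxy]dimethylsilane, via arenediazonium tetrafluoroborate 5 (not isolated)
Conditions: NOBF4, MeCN, −30 °C; then KI, −30 °C to rt
Reagents that add atoms: potassium iodide, [K+].[I-]; nitrosonium tetrafluoroborate, N#[O+].F[B-](F)(F)F (nitrogen and counter-ion of intermediate 5 only)
Why: Aprotic diazotisation with the nitrosonium salt avoids the aqueous mineral acid that would cleave the silyl ether, and iodide then replaces nitrogen (Sandmeyer-type iododediazoniation without copper), so iodine sits exactly where the amine was.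

Step 3
Reactants: 7 4-bromo-2-methoxyphenol
Product: 8 4-bromo-2-methoxyphenyl methanesulfonate
Conditions: MsCl, Et3N, CH2Cl2, 0 °C
Reagents that add atoms: methanesulfonyl chloride, CS(=O)(=O)Cl
Why: Standard O-sulfonylation of a phenol; the mesylate masks the phenol and makes ring C electron-poor for steps 6 and 7.

Step 4
Reactants: 8 4-bromo-2-methoxyphenyl methanesulfonate; 9 benzyl prop-2-yn-1-yl ether
Product: 10 4-[3-(benzyloxy)prop-1-yn-1-yl]-2-methoxyphenyl methanesulfonate
Conditions: Pd(PPh3)2Cl2, CuI, Et3N, DMF, 70 °C
Reagents that add atoms: none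
Why: Sonogashira coupling at the C–Br bond, which the para sulfonate activates; aryl mesylates do not undergo oxidative addition with triphenylphosphine-ligated palladium.

Step 5
Reactants: 10 4-[3-(benzyloxy)prop-1-yn-1-yl]-2-methoxyphenyl methanesulfonate
Product: 11 4-[(1Z)-3-(benzyloxy)prop-1-en-1-yl]-2-methoxyphenyl methanesulfonate
Conditions: H2 (1 atm), Pd/CaCO3 poisoned with Pb(OAc)2, quinoline, EtOAc, rt
Reagents that add atoms: none
Why: Lindlar-type semihydrogenation delivers both hydrogens to one face of the alkyne and so fixes the Z geometry; the poisoned catalyst leaves the benzyl ether and the aryl sulfonate untouched.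

Step 6
Reactants: 11 4-[(1Z)-3-(benzyloxy)prop-1-en-1-yl]-2-methoxyphenyl methanesulfonate
Product: 12 4-[(2R,3S)-3-(benzyloxymethyl)oxiran-2-yl]-2-methoxyphenyl methanesulfonate (cis)
Conditions: (R,R)-[N,N′-bis(3,5-di-tert-butylsalicylidene)cyclohexane-1,2-diaminato]MnCl (5 mol %), 4-phenylpyridine N-oxide, NaOCl (aq, pH 11.3), CH2Cl2, 0 °C
Reagents that add atoms: sodium hypochlorite, [Na+].[O-]Cl
Why: Jacobsen–Katsuki epoxidation, for which Z-aryl alkenes are the best substrates; by analogy with cis-β-methylstyrene and cis-cinnamates the (R,R)-catalyst should give the benzylic R epoxide, and the two new centres are set by catalyst control of the alkene face. Some trans-epoxide from the radical intermediate is expected and would be removed by chromatography.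

Step 7
Reactants: 6 tert-butyl[3-(4-iodo-3-methoxyphenyl)propoxy]dimethylsilane; 12 4-[(2R,3S)-3-(benzyloxymethyl)oxiran-2-yl]-2-methoxyphenyl methanesulfonate
Product: 13 4-[(2S,3R)-3-(benzyloxymethyl)-5-[3-(tert-butyldimethylsilyloxy)propyl]-7-methoxy-2,3-dihydro-1-benzofuran-2-yl]-2-methoxyphenyl methanesulfonate
Conditions: Pd(OAc)2 (10 mol %), XPhos (20 mol %), potassium 5-norbornene-2-carboxylate (50 mol %), K2CO3, NMP, 70 °C
Reagents that add atoms: none
Why: Proposed new method: zerovalent palladium inserts into the C7a–I bond of 6, the aryl–palladium species adds across the norbornene unit of the mediator and palladates the only free ortho position (C3a), giving a five-membered aryl–norbornyl palladacycle of divalent palladium. This electron-rich palladacycle is expected to open epoxide 12 at C3 by backside (SN2-type) attack, giving a tetravalent palladium alkyl that forms C3–C3a by reductive elimination; the closest known reaction type is the palladium/norbornene [3+2] annulation of aryl iodides with terminal epoxides to 2-substituted 2,3-dihydrobenzofurans, and an internal cis-disubstituted epoxide has not been shown in it. With both ortho positions now substituted (C7–OMe and C3), the mediator is expelled by β-carbon elimination, and ring B closes by C(sp2)–O reductive elimination from the six-membered aryl–palladium alkoxide (O1–C7a), a metal-templated [3+2] closure and not a polar exo or endo cyclisation. C3 is the one stereocentre set: it arises by inversion at the C3–O bond of 12 (stereospecific, substrate-controlled), while C2 keeps its C–O bond and configuration, so the cis-epoxide maps onto the trans-(2S,3R) product. The step needs opening at C3 and not at benzylic C2: the mesylate makes ring C electron-poor and disfavours ionising opening at C2, the aryl group shields C2 against the bulky palladacycle more than the benzyloxymethyl group shields C3, and no Lewis acid is present. Site selectivity on ring A is fixed by the C7 methoxy group, and chemoselectivity for C–I over C–OMs by the far faster oxidative addition of the iodide.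

Step 8
Reactants: 13 4-[(2S,3R)-3-(benzyloxymethyl)-5-[3-(tert-butyldimethylsilyloxy)propyl]-7-methoxy-2,3-dihydro-1-benzofuran-2-yl]-2-methoxyphenyl methanesulfonate
Product: 14 4-[(2S,3R)-3-(benzyloxymethyl)-5-(3-hydroxypropyl)-7-methoxy-2,3-dihydro-1-benzofuran-2-yl]-2-methoxyphenyl methanesulfonate
Conditions: HF·pyridine, THF/pyridine, 0 °C to rt
Reagents that add atoms: none
Why: Fluoride-driven cleavage of the primary silyl ether; the buffered acidic fluoride source leaves the aryl mesylate, the benzyl ether and the cyclic benzylic ether intact.

Step 9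
Reactants: 14 4-[(2S,3R)-3-(benzyloxymethyl)-5-(3-hydroxypropyl)-7-methoxy-2,3-dihydro-1-benzofuran-2-yl]-2-methoxyphenyl methanesulfonate
Product: 16 sodium 3-[(2S,3R)-3-(benzyloxymethyl)-7-methoxy-2-(3-methoxy-4-mesyloxyphenyl)-2,3-dihydro-1-benzofuran-5-yl]propyl sulfate, via pyridinium sulfate salt 15 (not isolated)
Conditions: SO3·pyridine, pyridine, rt; then aq NaHCO3
Reagents that add atoms: sulfur trioxide–pyridine complex, O=S(=O)([O-])[n+]1ccccc1; sodium hydrogencarbonate, [Na+].OC([O-])=O (sodium ion of 16)
Why: O-Sulfonation of the only free hydroxyl with the sulfur trioxide–pyridine complex; the phenol is masked as the mesylate and the second primary alcohol as the benzyl ether, so regiochemistry is not at issue.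

Step 10
Reactants: 16 sodium 3-[(2S,3R)-3-(benzyloxymethyl)-7-methoxy-2-(3-methoxy-4-mesyloxyphenyl)-2,3-dihydro-1-benzofuran-5-yl]propyl sulfate
Product: 17 sodium 3-[(2S,3R)-3-(hydroxymethyl)-7-methoxy-2-(3-methoxy-4-mesyloxyphenyl)-2,3-dihydro-1-benzofuran-5-yl]propyl sulfate
Conditions: H2 (1 atm), Pd/C, MeOH, rt
Reagents that add atoms: none
Why: Catalytic hydrogenolysis of the primary benzyl ether; sulfate monoester salts and aryl mesylates are neither reduced nor catalyst poisons, and the cyclic secondary C2–O1 benzylic bond on an electron-poor aryl ring should be cleaved far more slowly.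

Step 11
Reactants: 17 sodium 3-[(2S,3R)-3-(hydroxymethyl)-7-methoxy-2-(3-methoxy-4-mesyloxyphenyl)-2,3-dihydro-1-benzofuran-5-yl]propyl sulfate
Product: 19 3-[(2S,3R)-2-(4-hydroxy-3-methoxyphenyl)-3-(hydroxymethyl)-7-methoxy-2,3-dihydro-1-benzofuran-5-yl]propyl hydrogen sulfate, via phenoxide sulfate salt 18 (not isolated)
Conditions: KOH, MeOH/H2O, 60 °C; then 1 M HCl to pH 2 at 0 °C, desalting on C18 silica
Reagents that add atoms: potassium hydroxide, [K+].[OH-] (potassium ion of intermediate 18 only; 19 gains hydrogen only)
Why: Hydroxide cleaves the aryl methanesulfonate at sulfur (sulfonate ester saponification) while the alkyl sulfate monoanion is inert to base, and cold acidification then gives the phenol and the hydrogen sulfate. The trans arrangement is the thermodynamic one, so reversible phenoxide-assisted opening at C2 should not erode it.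

## Compound list

1 | 4-bromo-2-methoxyaniline | COc1cc(Br)ccc1N | starting material
2 | tert-butyl(dimethyl)(prop-2-en-1-yloxy)silane | C=CCO[Si](C)(C)C(C)(C)C | starting material
3 | 9-[3-(tert-butyldimethylsilyloxy)propyl]-9-borabicyclo[3.3.1]nonane | CC(C)(C)[Si](C)(C)OCCCB1C2CCCC1CCC2 | intermediate (not isolated)
4 | 4-[3-(tert-butyldimethylsilyloxy)propyl]-2-methoxyaniline | COc1cc(CCCO[Si](C)(C)C(C)(C)C)ccc1N | intermediate
5 | 4-[3-(tert-butyldimethylsilyloxy)propyl]-2-methoxybenzenediazonium tetrafluoroborate | COc1cc(CCCO[Si](C)(C)C(C)(C)C)ccc1[N+]#N.F[B-](F)(F)F | intermediate (not isolated)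
6 | tert-butyl[3-(4-iodo-3-methoxyphenyl)propoxy]dimethylsilane | COc1cc(CCCO[Si](C)(C)C(C)(C)C)ccc1I | intermediate
7 | 4-bromo-2-methoxyphenol | COc1cc(Br)ccc1O | starting material
8 | 4-bromo-2-methoxyphenyl methanesulfonate | COc1cc(Br)ccc1OS(C)(=O)=O | intermediate
9 | benzyl prop-2-yn-1-yl ether | C#CCOCc1ccccc1 | starting material
10 | 4-[3-(benzyloxy)prop-1-yn-1-yl]-2-methoxyphenyl methanesulfonate | COc1cc(C#CCOCc2ccccc2)ccc1OS(C)(=O)=O | intermediate
11 | 4-[(1Z)-3-(benzyloxy)prop-1-en-1-yl]-2-methoxyphenyl methanesulfonate | COc1cc(/C=C\COCc2ccccc2)ccc1OS(C)(=O)=O | intermediate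
12 | 4-[(2R,3S)-3-(benzyloxymethyl)oxiran-2-yl]-2-methoxyphenyl methanesulfonate (cis) | COc1cc([C@H]2O[C@H]2COCc2ccccc2)ccc1OS(C)(=O)=O | intermediate
13 | 4-[(2S,3R)-3-(benzyloxymethyl)-5-[3-(tert-butyldimethylsilyloxy)propyl]-7-methoxy-2,3-dihydro-1-benzofuran-2-yl]-2-methoxyphenyl methanesulfonate | COc1cc([C@H]2Oc3c(OC)cc(CCCO[Si](C)(C)C(C)(C)C)cc3[C@@H]2COCc2ccccc2)ccc1OS(C)(=O)=O | intermediate
14 | 4-[(2S,3R)-3-(benzyloxymethyl)-5-(3-hydroxypropyl)-7-methoxy-2,3-dihydro-1-benzofuran-2-yl]-2-methoxyphenyl methanesulfonate | COc1cc([C@H]2Oc3c(OC)cc(CCCO)cc3[C@@H]2COCc2ccccc2)ccc1OS(C)(=O)=O | intermediate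
15 | pyridinium 3-[(2S,3R)-3-(benzyloxymethyl)-7-methoxy-2-(3-methoxy-4-mesyloxyphenyl)-2,3-dihydro-1-benzofuran-5-yl]propyl sulfate | COc1cc([C@H]2Oc3c(OC)cc(CCCOS(=O)(=O)[O-])cc3[C@@H]2COCc2ccccc2)ccc1OS(C)(=O)=O.c1cc[nH+]cc1 | intermediate (not isolated)
16 | sodium 3-[(2S,3R)-3-(benzyloxymethyl)-7-methoxy-2-(3-methoxy-4-mesyloxyphenyl)-2,3-dihydro-1-benzofuran-5-yl]propyl sulfate | COc1cc([C@H]2Oc3c(OC)cc(CCCOS(=O)(=O)[O-])cc3[C@@H]2COCc2ccccc2)ccc1OS(C)(=O)=O.[Na+] | intermediate
17 | sodium 3-[(2S,3R)-3-(hydroxymethyl)-7-methoxy-2-(3-methoxy-4-mesyloxyphenyl)-2,3-dihydro-1-benzofuran-5-yl]propyl sulfate | COc1cc([C@H]2Oc3c(OC)cc(CCCOS(=O)(=O)[O-])cc3[C@@H]2CO)ccc1OS(C)(=O)=O.[Na+] | intermediate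
18 | potassium sodium salt of the phenoxide and sulfate of 19 | COc1cc([C@H]2Oc3c(OC)cc(CCCOS(=O)(=O)[O-])cc3[C@@H]2CO)ccc1[O-].[K+].[Na+] | intermediate (not isolated)
19 | 3-[(2S,3R)-2-(4-hydroxy-3-methoxyphenyl)-3-(hydroxymethyl)-7-methoxy-2,3-dihydro-1-benzofuran-5-yl]propyl hydrogen sulfate | COc1cc([C@H]2Oc3c(OC)cc(CCCOS(=O)(=O)O)cc3[C@@H]2CO)ccc1O | target

## Step count and least certain steps

Total: 11 steps. Longest linear sequence: 9 steps (7 to 19, steps 3 to 11); the aryl iodide branch is 2 steps (1 to 6).

**Step 7 (key step).**
- What may go wrong: opening of the epoxide at benzylic C2 in place of C3; no opening at all at a secondary carbon, so that the palladacycle decays by coupling with the mediator; opening by iodide before the palladacycle, which would lead to net retention at C3 and a cis ring; base- or palladium-induced isomerisation of the epoxide to a ketone; β-hydride loss from the palladium alkoxide in place of C–O bond formation.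
- Fallback (known reaction types): it sets out from 8 and from borane 3 and returns at 13.
 - 8 is borylated (B2(OH)4, Pd(OAc)2, XPhos, KOAc, EtOH) to [3-methoxy-4-(methylsulfonyloxy)phenyl]boronic acid F1.
 - Purchased 1-(2-hydroxy-3-methoxyphenyl)ethanone F2 is brominated para to the hydroxyl to 1-(5-bromo-2-hydroxy-3-methoxyphenyl)ethanone F3.
 - F3 is condensed with dimethylformamide dimethyl acetal and cyclised with acid to 6-bromo-8-methoxychromen-4-one F4.
 - Asymmetric conjugate addition of F1 to F4 (Pd(OCOCF3)2 with the appropriate enantiomer of t-BuPyOx) should give (2S)-flavanone F5.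
 - Oxidative ring contraction (PhI(OAc)2, H2SO4, trimethyl orthoformate) should give trans ester F6.
 - Reduction with LiBH4 gives alcohol F7.
 - Benzylation with benzyl 2,2,2-trichloroacetimidate and catalytic triflic acid gives benzyl ether F8.
 - B-alkyl Suzuki coupling of F8 with 3 gives 13.

**Step 6.**
- What may go wrong: leakage from cis to trans through the radical intermediate of oxygen transfer, and incomplete facial selectivity with the benzyloxymethyl substituent.
- Fallback: it sets out from 8 and returns at 12.
 - Sonogashira coupling of 8 with prop-2-yn-1-ol gives alkynol F9.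
 - Semihydrogenation (Pd/CaCO3 poisoned with Pb(OAc)2) gives Z-allylic alcohol F10.
 - Sharpless asymmetric epoxidation (Ti(OiPr)4, L-(+)-diethyl tartrate, t-BuOOH, molecular sieves, −20 °C) is a concerted, alcohol-directed oxygen transfer without cis/trans leakage and should give cis-epoxy alcohol F11.
 - Benzylation under neutral conditions (BnBr, Ag2O) gives 12.

**Step 2.**
- What may go wrong: loss of the diazonium group by reduction, azo coupling of the electron-rich aniline, and partial loss of the silyl group.
- Fallback: it sets out from 1 and returns at 6.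
 - Heck reaction of 1 with methyl acrylate gives aminocinnamate F12.
 - Hydrogenation (H2, Pd/C) gives amino ester F13.
 - Classical aqueous diazotisation and iodination (NaNO2, H2SO4; KI) gives iodo ester F14.
 - Reduction with LiBH4 gives iodo alcohol F15.
 - Silylation (TBSCl, imidazole) gives 6.

**Step 10.**
- What may go wrong: hydrogenolytic opening of the C2–O1 benzylic bond of ring B, or sluggish cleavage of the primary benzyl ether on the polar salt.
- Fallback: it sets out from 13 and returns at 18, and so at 19.
 - The benzyl ether of 13 is cleaved without hydrogen (BCl3·SMe2, CH2Cl2) to alcohol F16.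
 - Acetylation (Ac2O, pyridine) gives acetate F17.
 - Desilylation (HF·pyridine) gives alcohol F18.
 - Sulfation (SO3·pyridine; NaHCO3) gives sulfate F19.
 - KOH in aqueous methanol removes the acetate and the mesylate together to give 18, which is acidified to 19 as in step 11.

## Further compounds

F1 | step 7 | [3-methoxy-4-(methylsulfonyloxy)phenyl]boronic acid | COc1cc(B(O)O)ccc1OS(C)(=O)=O
F2 | step 7 | 1-(2-hydroxy-3-methoxyphenyl)ethanone (purchased) | COc1cccc(C(C)=O)c1O
F3 | step 7 | 1-(5-bromo-2-hydroxy-3-methoxyphenyl)ethanone | COc1cc(Br)cc(C(C)=O)c1O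
F4 | step 7 | 6-bromo-8-methoxy-4H-chromen-4-one | COc1cc(Br)cc2c1OC=CC2=O
F5 | step 7 | 4-[(2S)-6-bromo-8-methoxy-4-oxo-3,4-dihydro-2H-chromen-2-yl]-2-methoxyphenyl methanesulfonate | COc1cc([C@@H]2CC(=O)c3cc(Br)cc(OC)c3O2)ccc1OS(C)(=O)=O
F6 | step 7 | methyl (2S,3S)-5-bromo-7-methoxy-2-(3-methoxy-4-mesyloxyphenyl)-2,3-dihydro-1-benzofuran-3-carboxylate (trans) | COc1cc([C@H]2Oc3c(OC)cc(Br)cc3[C@@H]2C(=O)OC)ccc1OS(C)(=O)=O
F7 | step 7 | 4-[(2S,3R)-5-bromo-3-(hydroxymethyl)-7-methoxy-2,3-dihydro-1-benzofuran-2-yl]-2-methoxyphenyl methanesulfonate | COc1cc([C@H]2Oc3c(OC)cc(Br)cc3[C@@H]2CO)ccc1OS(C)(=O)=O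
F8 | step 7 | 4-[(2S,3R)-3-(benzyloxymethyl)-5-bromo-7-methoxy-2,3-dihydro-1-benzofuran-2-yl]-2-methoxyphenyl methanesulfonate | COc1cc([C@H]2Oc3c(OC)cc(Br)cc3[C@@H]2COCc2ccccc2)ccc1OS(C)(=O)=O
F9 | step 6 | 4-(3-hydroxyprop-1-yn-1-yl)-2-methoxyphenyl methanesulfonate | COc1cc(C#CCO)ccc1OS(C)(=O)=O
F10 | step 6 | 4-[(1Z)-3-hydroxyprop-1-en-1-yl]-2-methoxyphenyl methanesulfonate | COc1cc(/C=C\CO)ccc1OS(C)(=O)=O
F11 | step 6 | 4-[(2R,3S)-3-(hydroxymethyl)oxiran-2-yl]-2-methoxyphenyl methanesulfonate (cis) | COc1cc([C@H]2O[C@H]2CO)ccc1OS(C)(=O)=O
F12 | step 2 | methyl (2E)-3-(4-amino-3-methoxyphenyl)prop-2-enoate | COC(=O)/C=C/c1ccc(N)c(OC)c1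
F13 | step 2 | methyl 3-(4-amino-3-methoxyphenyl)propanoate | COC(=O)CCc1ccc(N)c(OC)c1
F14 | step 2 | methyl 3-(4-iodo-3-methoxyphenyl)propanoate | COC(=O)CCc1ccc(I)c(OC)c1
F15 | step 2 | 3-(4-iodo-3-methoxyphenyl)propan-1-ol | OCCCc1ccc(I)c(OC)c1
F16 | step 10 | 4-[(2S,3R)-5-[3-(tert-butyldimethylsilyloxy)propyl]-3-(hydroxymethyl)-7-methoxy-2,3-dihydro-1-benzofuran-2-yl]-2-methoxyphenyl methanesulfonate | COc1cc([C@H]2Oc3c(OC)cc(CCCO[Si](C)(C)C(C)(C)C)cc3[C@@H]2CO)ccc1OS(C)(=O)=O
F17 | step 10 | [(2S,3R)-5-[3-(tert-butyldimethylsilyloxy)propyl]-7-methoxy-2-(3-methoxy-4-mesyloxyphenyl)-2,3-dihydro-1-benzofuran-3-yl]methyl acetate | COc1cc([C@H]2Oc3c(OC)cc(CCCO[Si](C)(C)C(C)(C)C)cc3[C@@H]2COC(C)=O)ccc1OS(C)(=O)=O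
F18 | step 10 | [(2S,3R)-5-(3-hydroxypropyl)-7-methoxy-2-(3-methoxy-4-mesyloxyphenyl)-2,3-dihydro-1-benzofuran-3-yl]methyl acetate | COc1cc([C@H]2Oc3c(OC)cc(CCCO)cc3[C@@H]2COC(C)=O)ccc1OS(C)(=O)=O
F19 | step 10 | sodium 3-[(2S,3R)-3-(acetoxymethyl)-7-methoxy-2-(3-methoxy-4-mesyloxyphenyl)-2,3-dihydro-1-benzofuran-5-yl]propyl sulfate | COc1cc([C@H]2Oc3c(OC)cc(CCCOS(=O)(=O)[O-])cc3[C@@H]2COC(C)=O)ccc1OS(C)(=O)=O.[Na+]
A1 | alternative 1 | tert-butyl{3-[(2S,3R)-2-(4-benzyloxy-3-methoxyphenyl)-3-(benzyloxymethyl)-7-methoxy-2,3-dihydro-1-benzofuran-5-yl]propoxy}dimethylsilane | COc1cc([C@H]2Oc3c(OC)cc(CCCO[Si](C)(C)C(C)(C)C)cc3[C@@H]2COCc2ccccc2)ccc1OCc1ccccc1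
A2 | alternative 1 | 2-[2-(benzyloxy)-1-(4-methylphenylsulfonyl)ethyl]-4-[3-(tert-butyldimethylsilyloxy)propyl]-6-methoxyphenol (racemic) | COc1cc(CCCO[Si](C)(C)C(C)(C)C)cc(C(COCc2ccccc2)S(=O)(=O)c2ccc(C)cc2)c1O
A3 | alternative 1 | 1-(4-benzyloxy-3-methoxybenzyl)thiolan-1-ium bromide | COc1cc(C[S+]2CCCC2)ccc1OCc1ccccc1.[Br-]
A4 | alternative 2 | methyl (2S,3S)-5-bromo-7-methoxy-2-(3-methoxy-4-mesyloxyphenyl)-2,3-dihydro-1-benzofuran-3-carboxylate (trans) | COc1cc([C@H]2Oc3c(OC)cc(Br)cc3[C@@H]2C(=O)OC)ccc1OS(C)(=O)=O
A5 | alternative 2 | 4-[(2S)-6-bromo-8-methoxy-4-oxo-3,4-dihydro-2H-chromen-2-yl]-2-methoxyphenyl methanesulfonate | COc1cc([C@@H]2CC(=O)c3cc(Br)cc(OC)c3O2)ccc1OS(C)(=O)=O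
A6 | alternative 3 | 4-[(2S,3R)-3-(benzyloxymethyl)-5-bromo-7-methoxy-2,3-dihydro-1-benzofuran-2-yl]-2-methoxyphenol | COc1cc([C@H]2Oc3c(OC)cc(Br)cc3[C@@H]2COCc2ccccc2)ccc1O
A7 | alternative 3 | 2-[(2R)-1-(benzyloxy)-3-(4-hydroxy-3-methoxyphenyl)propan-2-yl]-4-bromo-6-methoxyphenol | COc1cc(C[C@@H](COCc2ccccc2)c2cc(Br)cc(OC)c2O)ccc1O
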